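All runs stem from a simulated flask on assumed constants; the scatter is artificial.

Into a closed, stirred vessel of constant volume goes substrate, held isothermal, and we follow target and side product.

| flask | substrate | remark | time |
|---|---|---|---|
| autumn | 0.29 M | run made earlier |  |
| dusk | 0.88 M | run made earlier |  |
| noon | 2.6 M | run made earlier |  |
| north | 0.30 M |  | 10 h |
| north-east | 0.60 M |  | 10 h |
| west | 1.2 M |  | 10 h |
| north-west | 2.5 M |  | 10 h |

| run | time / h | target / % | side product / % |
|---|---|---|---|
| autumn | 0.833 | 2 | 1 |
| autumn | 1.50 | 0 | 2 |
| autumn | 3.00 | 7 | 2 |
| autumn | 5.00 | 11 | 0 |
| autumn | 10.0 | 24 | 9 |
| dusk | 2.00 | 6 | 0 |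
| dusk | 4.00 | 4 | 0 |
| dusk | 6.00 | 11 | 3 |
| dusk | 8.00 | 16 | 5 |
| dusk | 10.0 | 20 | 6 |
| noon | 0.833 | 0 | 0 |
| noon | 2.50 | 1 | 3 |
| noon | 5.00 | 7 | 0 |
| noon | 8.00 | 14 | 7 |
| noon | 10.0 | 18 | 5 |

(readings scatter by 2 percentage points)

- the earlier runs were read with a standard deviation of 2 percentage points
- "hardly changes" means that all values lie within two and a half points (for a concentration: within two and a half percent of the largest)

1. share of target in all that became target or side product for north, north-east, west, north-west, in this order
2. the shape of the row from first to last (rises, then falls / rises all the way / falls all the way / hardly changes / falls, then rises)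

We write the balance of substrate at 10.0 h: what was charged is target, plus side product, plus a rest we do not read. In the autumn run target and side product together hold 33.0%, and in the noon run 23.0%, less, so the rest reads larger at the larger charge.

Now we turn the question round. For the row to rise or fall, the share of target in target plus side product would have to leave the band called hardly changes. With two routes of the same order in substrate, a loss ahead of their fork shrinks both products together and leaves that share alone, so the rest would have to take from one route harder than from the other.

The readings at that time give 72.7% for autumn, 76.9% for dusk and 78.3% for noon. Noon reads higher than autumn by 5.6 percentage points, but the side product of noon is a reading of 5% with a scatter of 2 points, and we read that gap as scatter. The flasks, 0.30 M to 2.5 M, lie inside the range of the runs, 0.29 M to 2.6 M. So we pool the last readings of the runs and get 75.6% for the split, which is target divided by target plus side product, the selectivity as these readings show it, and we expect it in north, north-east, west and north-west.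

The forecast, whose level differs from our split, gives 74% at each of the charges, so hardly changes: “I expect a share of about 74% at every concentration, so the row should hardly change.”

The flasks give 79.1%, 79.2%, 79.2% and 79.2%, so the row hardly changes.

    substrate → intermediate A (k = 0.0130 min⁻¹)
    intermediate A → intermediate B (k = 0.00220 min⁻¹)
    substrate → intermediate C (k = 0.00700 min⁻¹)
    intermediate B → target (k = 0.00110 min⁻¹)
    intermediate C → intermediate D (k = 0.0380 min⁻¹)
    intermediate D → side product (k = 0.00400 min⁻¹)
    intermediate D ⇌ intermediate B (K = 16.0, k = 0.110 min⁻¹)
    2 substrate → self-condensation product (k = 0.00450 M⁻¹ min⁻¹)

In north-west the self-condensation product holds 33.0% of the charge at 10.0 h, each counted as two substrate, against 6.20% in north, and taking that path out makes no difference to the share of north-west. Our split of 75.6%, put on north-west at 10.0 h, where target and side product together hold 22.0%, gives 16.6% of target, and north-west holds 17.4%.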